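**Strategy.** The target is a biflavone joined from C6 of unit 1 to C8 of unit 2. The plan rests on opening the pyranone of unit 1 at O1–C8a, C4–C4a and O1–C2. In one operation a 4-aryl-3,5-dialkoxybenzyne inserts into the C–O bond of 3-(4-methoxyphenyl)propiolic acid and the resulting phenoxide ynone closes the ring. This exploits the neighbouring ring A carbons C8a and C4a, polarised by the C5 oxygen. The precursor is a biaryl ortho-silyl aryl triflate with a symmetric ring A. Isopropyl ethers replace benzyl ethers, which permits lithiation chemistry and C–H borylation on the way in and a single BCl3 unmasking at the end.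

Key step: step 7

Assumption: the target SMILES carries no descriptor for the C6–C8 biaryl axis, so the axis is not controlled and every compound from 11 onward is racemic about it.

Design remark: benzyl ethers are avoided because the carbon between two benzyloxy groups is not reached cleanly by electrophiles or alkyllithiums, benzyl phenyl rings would compete in the borylation of step 4, and a benzyloxy group peri to the chromone carbonyl is acid-labile; compounds 15 and 19 keep the skeletons of the aryne precursor and of the insertion product.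

**Route**

Step 1
Reactants: 1 3,5-dimethoxyphenol
Product: 2 1,3-dimethoxy-5-(methoxymethoxy)benzene
Conditions: MOMCl, i-Pr2NEt, CH2Cl2, 0 °C to rt
Reagents that add atoms: chloromethyl methyl ether, COCCl
Why: O-Alkylation of the phenol with chloromethyl methyl ether (Williamson-type acetal formation) masks the oxygen that becomes O1 of unit 2 as a group that also directs the lithiation of step 2.

Step 2
Reactants: 2 1,3-dimethoxy-5-(methoxymethoxy)benzene
Product: 4 2-iodo-1,5-dimethoxy-3-(methoxymethoxy)benzene, via aryllithium 3 (not isolated)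
Conditions: n-BuLi, THF, 0 °C; I2, −78 °C to rt
Reagents that add atoms: iodine, [I][I]
Why: Directed ortho-metalation, in which the chelating MOM oxygen and the adjacent methoxy group together place lithium on the carbon between them, followed by iodinolysis to an iodide that can be purified from any isomer lithiated between the two methoxy groups.

Step 3
Reactants: 5 1,3-diisopropoxybenzene; 4 2-iodo-1,5-dimethoxy-3-(methoxymethoxy)benzene
Product: 8 2',6'-diisopropoxy-2,4-dimethoxy-6-(methoxymethoxy)biphenyl, via aryllithium 6 (not isolated), via arylzinc chloride 7 (not isolated)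
Conditions: n-BuLi, THF, 0 °C to rt; ZnCl2, THF; then 4, Pd2(dba)3 (2 mol %), RuPhos (8 mol %), THF/NMP, 80 °C
Reagents that add atoms: none
Why: Cooperative directed ortho-lithiation between the two isopropoxy groups (the only doubly activated site), transmetalation to zinc and Negishi cross-coupling under Pd2(dba)3/RuPhos, a combination established for tetra-ortho-substituted biaryls that avoids the protodeboronation typical of 2,6-dialkoxyarylboronic acids.

Step 4
Reactants: 8 2',6'-diisopropoxy-2,4-dimethoxy-6-(methoxymethoxy)biphenyl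
Product: 10 3,5-diisopropoxy-4-[2,4-dimethoxy-6-(methoxymethoxy)phenyl]phenol, via arylboronate 9 (not isolated)
Conditions: [Ir(OMe)(cod)]2 (1.5 mol %), dtbpy (3 mol %), B2pin2, THF, 80 °C; then aq. NaOH, H2O2, 0 °C
Reagents that add atoms: hydrogen peroxide, OO
Why: Sterically governed iridium-catalysed aromatic C–H borylation followed by peroxide oxidation of the boronate, which should place the phenol para to the biaryl bond because that is the only aryl C–H in 8 without an ortho substituent.

Step 5
Reactants: 10 3,5-diisopropoxy-4-[2,4-dimethoxy-6-(methoxymethoxy)phenyl]phenol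
Product: 11 2-bromo-3,5-diisopropoxy-4-[2,4-dimethoxy-6-(methoxymethoxy)phenyl]phenol
Conditions: NBS (1.0 equiv), i-Pr2NH (0.1 equiv), CH2Cl2, −78 to 0 °C
Reagents that add atoms: N-bromosuccinimide, O=C1CCC(=O)N1Br
Why: Amine-mediated ortho-bromination of a phenol (electrophilic aromatic substitution through the N-bromoamine), in which the hydrogen-bonded phenol ring should react faster than the triether ring, the para position is blocked and the two ortho positions are equivalent, so one equivalent should give a single monobromide.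

Step 6
Reactants: 11 2-bromo-3,5-diisopropoxy-4-[2,4-dimethoxy-6-(methoxymethoxy)phenyl]phenol
Product: 15 3,5-diisopropoxy-4-[2,4-dimethoxy-6-(methoxymethoxy)phenyl]-2-(trimethylsilyl)phenyl trifluoromethanesulfonate, via trimethylsilyl ether 12 (not isolated), via aryllithium 13 (not isolated), via lithium phenoxide 14 (not isolated)
Conditions: HMDS, THF, 65 °C, then concentrate; n-BuLi, THF, −100 to −80 °C; Tf2O, −100 °C to rt
Reagents that add atoms: hexamethyldisilazane, C[Si](C)(C)N[Si](C)(C)C; trifluoromethanesulfonic anhydride, O=S(=O)(OS(=O)(=O)C(F)(F)F)C(F)(F)F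
Why: O-Silylation, bromine–lithium exchange and retro-Brook (1,3 oxygen-to-carbon) silyl migration deliver the ortho-silyl phenoxide, which is trapped as the triflate in the same flask, a standard route to ortho-silylaryl triflates that isopropyl, methyl and MOM ethers tolerate.

Step 7
Reactants: 15 3,5-diisopropoxy-4-[2,4-dimethoxy-6-(methoxymethoxy)phenyl]-2-(trimethylsilyl)phenyl trifluoromethanesulfonate; 16 3-(4-methoxyphenyl)propiolic acid
Product: 19 5,7-diisopropoxy-6-[2,4-dimethoxy-6-(methoxymethoxy)phenyl]-2-(4-methoxyphenyl)chromen-4-one, via aryne 17 (not isolated), via caesium phenoxide ynone 18 (not isolated)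
Conditions: 16 (1.2 equiv), CsF (4 equiv), THF, 125 °C, sealed tube
Reagents that add atoms: none
Why: Fluoride strips the silyl group and triflate departs to give aryne 17; the caesium carboxylate of 16 adds through oxygen to the aryne carbon remote from the isopropoxy group (the future C8a), the aryl anion at the neighbouring carbon (the future C4a) attacks the ester carbonyl in a four-membered cyclic pathway, and its collapse moves the acyl group from oxygen to carbon, leaving phenoxide ynone 18. The closest known reaction type is the fluoride-triggered insertion of arynes into the C–O bond of carboxylic acids, which with arylpropiolic acids carries on to flavones. The pyranone of unit 1 closes by 6-endo-dig oxa-Michael addition of the phenoxide oxygen to the β-carbon of the ynone (O1–C2), and the resulting allenolate is protonated at C3. No stereocentre is created. The step needs the carboxylate to enter at C8a and the ring to close endo and not 5-exo: the inductive pull of the C5 isopropoxy oxygen stabilises negative charge on the adjacent aryne carbon so that the nucleophile attacks the distal one, the symmetry of ring A leaves only one possible aryne, and the conjugate polarisation of the ynone sends oxygen to the β-carbon. A hot, aprotic medium and excess CsF are chosen so that acyl transfer outruns protonation of the aryl anion.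

Step 8
Reactants: 19 5,7-diisopropoxy-6-[2,4-dimethoxy-6-(methoxymethoxy)phenyl]-2-(4-methoxyphenyl)chromen-4-one
Product: 20 6-(2-hydroxy-4,6-dimethoxyphenyl)-5,7-diisopropoxy-2-(4-methoxyphenyl)chromen-4-one
Conditions: p-TsOH·H2O (0.2 equiv), MeOH/CH2Cl2, 40 °C
Reagents that add atoms: none
Why: Acid-catalysed transacetalisation of the aryl MOM ether with methanol frees the phenol of unit 2 under conditions too mild to touch the isopropyl and methyl ethers or the chromone.

Step 9
Reactants: 20 6-(2-hydroxy-4,6-dimethoxyphenyl)-5,7-diisopropoxy-2-(4-methoxyphenyl)chromen-4-one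
Product: 22 3-[5,7-diisopropoxy-2-(4-methoxyphenyl)-4-oxochromen-6-yl]-2-hydroxy-4,6-dimethoxybenzaldehyde, via hydroxymethylphenol 21 (not isolated)
Conditions: MgCl2, Et3N, (CH2O)n, MeCN, 80 °C
Reagents that add atoms: paraformaldehyde (formaldehyde), C=O
Why: Magnesium-mediated ortho-formylation of a phenol (Casnati–Skattebøl reaction), in which the magnesium phenoxide delivers formaldehyde only ortho to oxygen, where a single position is free, and a second formaldehyde takes the hydride, so the carbon that becomes C4 of unit 2 is installed without acid.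

Step 10
Reactants: 22 3-[5,7-diisopropoxy-2-(4-methoxyphenyl)-4-oxochromen-6-yl]-2-hydroxy-4,6-dimethoxybenzaldehyde; 23 1-ethynyl-4-methoxybenzene
Product: 25 6-{2-hydroxy-3-[1-hydroxy-3-(4-methoxyphenyl)prop-2-yn-1-yl]-4,6-dimethoxyphenyl}-5,7-diisopropoxy-2-(4-methoxyphenyl)chromen-4-one, via lithium acetylide 24 (not isolated)
Conditions: 23 (3 equiv), n-BuLi (2.8 equiv), THF, −78 °C; then 22, −78 to −20 °C; aq. NH4Cl
Reagents that add atoms: none
Why: 1,2-Addition of a lithium acetylide to an aldehyde, which even after deprotonation of the phenol should be far more electrophilic than the hindered vinylogous-ester carbonyl of the chromone at low temperature; the new carbinol centre is formed without control and is erased by the oxidation of step 11.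

Step 11
Reactants: 25 6-{2-hydroxy-3-[1-hydroxy-3-(4-methoxyphenyl)prop-2-yn-1-yl]-4,6-dimethoxyphenyl}-5,7-diisopropoxy-2-(4-methoxyphenyl)chromen-4-one
Product: 28 5,7-diisopropoxy-6-[5,7-dimethoxy-2-(4-methoxyphenyl)-4-oxochromen-8-yl]-2-(4-methoxyphenyl)chromen-4-one, via hydroxy ynone 26 (not isolated), via enaminone 27 (not isolated)
Conditions: MnO2, CH2Cl2, rt; filter; Et2NH, EtOH, 50 °C
Reagents that add atoms: none
Why: Manganese dioxide oxidises the benzylic propargylic alcohol to the ortho-hydroxyaryl ynone, and conjugate addition of diethylamine gives an enaminone that can only cyclise by 6-endo addition–elimination of the phenol, a known flavone closure that rules out the aurone.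

Step 12
Reactants: 28 5,7-diisopropoxy-6-[5,7-dimethoxy-2-(4-methoxyphenyl)-4-oxochromen-8-yl]-2-(4-methoxyphenyl)chromen-4-one
Product: 29 5,7-dihydroxy-6-[5-hydroxy-7-methoxy-2-(4-methoxyphenyl)-4-oxochromen-8-yl]-2-(4-methoxyphenyl)chromen-4-one
Conditions: BCl3 (1 M in CH2Cl2, excess), CH2Cl2, −78 to 0 °C; then MeOH, aq. NaHCO3
Reagents that add atoms: none
Why: Lewis-acid ether cleavage with BCl3 should remove the two isopropyl ethers (secondary alkyl) and the C5 methyl ether of unit 2, which is chelated to the C4 carbonyl, while the unchelated methyl ethers at C7 of unit 2 and on both 4-methoxyphenyl rings are left at or below 0 °C.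

**Compound list**

1 | 3,5-dimethoxyphenol | COc1cc(O)cc(OC)c1 | starting material
2 | 1,3-dimethoxy-5-(methoxymethoxy)benzene | COCOc1cc(OC)cc(OC)c1 | intermediate
3 | [2,4-dimethoxy-6-(methoxymethoxy)phenyl]lithium | [Li]c1c(OC)cc(OC)cc1OCOC | intermediate
4 | 2-iodo-1,5-dimethoxy-3-(methoxymethoxy)benzene | COCOc1cc(OC)cc(OC)c1I | intermediate
5 | 1,3-diisopropoxybenzene | CC(C)Oc1cccc(OC(C)C)c1 | starting material
6 | (2,6-diisopropoxyphenyl)lithium | [Li]c1c(OC(C)C)cccc1OC(C)C | intermediate
7 | (2,6-diisopropoxyphenyl)zinc chloride | Cl[Zn]c1c(OC(C)C)cccc1OC(C)C | intermediate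
8 | 2',6'-diisopropoxy-2,4-dimethoxy-6-(methoxymethoxy)biphenyl | COCOc1cc(OC)cc(OC)c1-c1c(OC(C)C)cccc1OC(C)C | intermediate
9 | 2-{3,5-diisopropoxy-4-[2,4-dimethoxy-6-(methoxymethoxy)phenyl]phenyl}-4,4,5,5-tetramethyl-1,3,2-dioxaborolane | COCOc1cc(OC)cc(OC)c1-c1c(OC(C)C)cc(B2OC(C)(C)C(C)(C)O2)cc1OC(C)C | intermediate
10 | 3,5-diisopropoxy-4-[2,4-dimethoxy-6-(methoxymethoxy)phenyl]phenol | COCOc1cc(OC)cc(OC)c1-c1c(OC(C)C)cc(O)cc1OC(C)C | intermediate
11 | 2-bromo-3,5-diisopropoxy-4-[2,4-dimethoxy-6-(methoxymethoxy)phenyl]phenol (racemic axis) | COCOc1cc(OC)cc(OC)c1-c1c(OC(C)C)cc(O)c(Br)c1OC(C)C | intermediate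
12 | {2-bromo-3,5-diisopropoxy-4-[2,4-dimethoxy-6-(methoxymethoxy)phenyl]phenoxy}trimethylsilane | COCOc1cc(OC)cc(OC)c1-c1c(OC(C)C)cc(O[Si](C)(C)C)c(Br)c1OC(C)C | intermediate
13 | {2,4-diisopropoxy-3-[2,4-dimethoxy-6-(methoxymethoxy)phenyl]-6-(trimethylsilyloxy)phenyl}lithium | COCOc1cc(OC)cc(OC)c1-c1c(OC(C)C)cc(O[Si](C)(C)C)c([Li])c1OC(C)C | intermediate
14 | lithium 3,5-diisopropoxy-4-[2,4-dimethoxy-6-(methoxymethoxy)phenyl]-2-(trimethylsilyl)phenolate | COCOc1cc(OC)cc(OC)c1-c1c(OC(C)C)cc(O[Li])c([Si](C)(C)C)c1OC(C)C | intermediate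
15 | 3,5-diisopropoxy-4-[2,4-dimethoxy-6-(methoxymethoxy)phenyl]-2-(trimethylsilyl)phenyl trifluoromethanesulfonate | C[Si](C)(C)c1c(OS(=O)(=O)C(F)(F)F)cc(OC(C)C)c(-c2c(OC)cc(OC)cc2OCOC)c1OC(C)C | intermediate
16 | 3-(4-methoxyphenyl)propiolic acid | COc1ccc(C#CC(=O)O)cc1 | starting material
17 | 3,5-diisopropoxy-4-[2,4-dimethoxy-6-(methoxymethoxy)phenyl]benzyne (triple bond C1–C2) | C1#CC(OC(C)C)=C(c2c(OC)cc(OC)cc2OCOC)C(OC(C)C)=C1 | intermediate
18 | caesium 3,5-diisopropoxy-4-[2,4-dimethoxy-6-(methoxymethoxy)phenyl]-2-[3-(4-methoxyphenyl)propioloyl]phenolate | [Cs+].[O-]c1cc(OC(C)C)c(-c2c(OC)cc(OC)cc2OCOC)c(OC(C)C)c1C(=O)C#Cc1ccc(OC)cc1 | intermediate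
19 | 5,7-diisopropoxy-6-[2,4-dimethoxy-6-(methoxymethoxy)phenyl]-2-(4-methoxyphenyl)chromen-4-one | COc1ccc(-c2cc(=O)c3c(OC(C)C)c(-c4c(OC)cc(OC)cc4OCOC)c(OC(C)C)cc3o2)cc1 | intermediate
20 | 6-(2-hydroxy-4,6-dimethoxyphenyl)-5,7-diisopropoxy-2-(4-methoxyphenyl)chromen-4-one | COc1ccc(-c2cc(=O)c3c(OC(C)C)c(-c4c(OC)cc(OC)cc4O)c(OC(C)C)cc3o2)cc1 | intermediate
21 | 6-[2-hydroxy-3-(hydroxymethyl)-4,6-dimethoxyphenyl]-5,7-diisopropoxy-2-(4-methoxyphenyl)chromen-4-one (present as its magnesium salt) | COc1ccc(-c2cc(=O)c3c(OC(C)C)c(-c4c(OC)cc(OC)c(CO)c4O)c(OC(C)C)cc3o2)cc1 | intermediate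
22 | 3-[5,7-diisopropoxy-2-(4-methoxyphenyl)-4-oxochromen-6-yl]-2-hydroxy-4,6-dimethoxybenzaldehyde | COc1ccc(-c2cc(=O)c3c(OC(C)C)c(-c4c(OC)cc(OC)c(C=O)c4O)c(OC(C)C)cc3o2)cc1 | intermediate
23 | 1-ethynyl-4-methoxybenzene | C#Cc1ccc(OC)cc1 | starting material
24 | lithium (4-methoxyphenyl)acetylide | [Li]C#Cc1ccc(OC)cc1 | intermediate
25 | 6-{2-hydroxy-3-[1-hydroxy-3-(4-methoxyphenyl)prop-2-yn-1-yl]-4,6-dimethoxyphenyl}-5,7-diisopropoxy-2-(4-methoxyphenyl)chromen-4-one (carbinol centre uncontrolled, mixture of diastereomers) | COc1ccc(-c2cc(=O)c3c(OC(C)C)c(-c4c(OC)cc(OC)c(C(O)C#Cc5ccc(OC)cc5)c4O)c(OC(C)C)cc3o2)cc1 | intermediate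
26 | 6-{2-hydroxy-4,6-dimethoxy-3-[3-(4-methoxyphenyl)propioloyl]phenyl}-5,7-diisopropoxy-2-(4-methoxyphenyl)chromen-4-one | COc1ccc(-c2cc(=O)c3c(OC(C)C)c(-c4c(OC)cc(OC)c(C(=O)C#Cc5ccc(OC)cc5)c4O)c(OC(C)C)cc3o2)cc1 | intermediate
27 | 6-{3-[3-(diethylamino)-3-(4-methoxyphenyl)acryloyl]-2-hydroxy-4,6-dimethoxyphenyl}-5,7-diisopropoxy-2-(4-methoxyphenyl)chromen-4-one (alkene geometry uncontrolled and without consequence) | COc1ccc(-c2cc(=O)c3c(OC(C)C)c(-c4c(OC)cc(OC)c(C(=O)C=C(N(CC)CC)c5ccc(OC)cc5)c4O)c(OC(C)C)cc3o2)cc1 | intermediate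
28 | 5,7-diisopropoxy-6-[5,7-dimethoxy-2-(4-methoxyphenyl)-4-oxochromen-8-yl]-2-(4-methoxyphenyl)chromen-4-one | COc1ccc(-c2cc(=O)c3c(OC(C)C)c(-c4c(OC)cc(OC)c5c(=O)cc(-c6ccc(OC)cc6)oc45)c(OC(C)C)cc3o2)cc1 | intermediate
29 | 5,7-dihydroxy-6-[5-hydroxy-7-methoxy-2-(4-methoxyphenyl)-4-oxochromen-8-yl]-2-(4-methoxyphenyl)chromen-4-one (CNP0146326.0) | COc1ccc(-c2cc(=O)c3c(O)c(-c4c(OC)cc(O)c5c(=O)cc(-c6ccc(OC)cc6)oc45)c(O)cc3o2)cc1 | target

**Step count**

Total steps: 12. Longest linear sequence: 12 steps (1 to 29 through steps 1–12; compounds 5, 16 and 23 enter at steps 3, 7 and 10).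

**Steps most likely to fail**

Step 7. The aryl anion may be protonated before the acyl group has migrated, which would stop at the aryl ester; the propiolate may lose CO2 at 125 °C; or addition to the hindered aryne may be slow. The fallback gives up the aryne and makes the same ynone stepwise, setting out from phenol 10 and rejoining the route at flavone 19. Phenol 10 is formylated ortho to oxygen (MgCl2, Et3N, paraformaldehyde; both ortho positions are equivalent) to give 2-hydroxy-4,6-diisopropoxy-5-[2,4-dimethoxy-6-(methoxymethoxy)phenyl]benzaldehyde F1. Lithium acetylide 24 adds to give the propargylic alcohol F2. MnO2 oxidises this to the hydroxy ynone F3, the free phenol of 18. Diethylamine in ethanol converts it through the enaminone F4 into 19.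

Step 3. Transmetalation and reductive elimination at a palladium centre that must carry two 2,6-dialkoxyaryl groups may be slow, so that reduction of the iodide or homocoupling takes over. The fallback changes to a boron-based coupling with the roles of the two rings exchanged; it sets out from 5 and 2 and returns at biaryl 8. Aryllithium 6 (from 5) is quenched with iodine to give 2-iodo-1,3-diisopropoxybenzene F5. Aryllithium 3 (from 2) is quenched with B(OMe)3 and hydrolysed to [2,4-dimethoxy-6-(methoxymethoxy)phenyl]boronic acid F6. Suzuki–Miyaura coupling of the two (Pd(OAc)2, SPhos, K3PO4, toluene/H2O, 100 °C) gives 8.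

Step 10. The acetylide may attack the chromone carbonyl of unit 1, or addition to an aldehyde deactivated by the neighbouring phenoxide may stay incomplete. The fallback is the classical acetophenone route, setting out from phenol 20 and returning at 28. Ac2O and BF3·OEt2 (CH2Cl2, 0 to 40 °C, then aqueous NaOAc) effect O-acetylation and Fries rearrangement to the ortho-hydroxyacetophenone 6-(3-acetyl-2-hydroxy-4,6-dimethoxyphenyl)-5,7-diisopropoxy-2-(4-methoxyphenyl)chromen-4-one F7. LiN(SiMe3)2 (4 equiv) and 4-methoxybenzoyl chloride (THF, −78 °C to rt) give the 1,3-diketone F8 by Baker–Venkataraman-type C-aroylation. p-TsOH·H2O in toluene at 80 °C cyclodehydrates F8 to 28; loss of the peri isopropyl group under the Lewis acid would not change the final product.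

**Further compounds**

F1 | step 7 | 2-hydroxy-4,6-diisopropoxy-5-[2,4-dimethoxy-6-(methoxymethoxy)phenyl]benzaldehyde | O=Cc1c(O)cc(OC(C)C)c(-c2c(OC)cc(OC)cc2OCOC)c1OC(C)C
F2 | step 7 | 1-{2-hydroxy-4,6-diisopropoxy-5-[2,4-dimethoxy-6-(methoxymethoxy)phenyl]phenyl}-3-(4-methoxyphenyl)prop-2-yn-1-ol (carbinol centre uncontrolled) | COc1ccc(C#CC(O)c2c(O)cc(OC(C)C)c(-c3c(OC)cc(OC)cc3OCOC)c2OC(C)C)cc1
F3 | step 7 | 1-{2-hydroxy-4,6-diisopropoxy-5-[2,4-dimethoxy-6-(methoxymethoxy)phenyl]phenyl}-3-(4-methoxyphenyl)prop-2-yn-1-one | COc1ccc(C#CC(=O)c2c(O)cc(OC(C)C)c(-c3c(OC)cc(OC)cc3OCOC)c2OC(C)C)cc1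
F4 | step 7 | 3-(diethylamino)-1-{2-hydroxy-4,6-diisopropoxy-5-[2,4-dimethoxy-6-(methoxymethoxy)phenyl]phenyl}-3-(4-methoxyphenyl)prop-2-en-1-one (alkene geometry uncontrolled) | CCN(CC)C(=CC(=O)c1c(O)cc(OC(C)C)c(-c2c(OC)cc(OC)cc2OCOC)c1OC(C)C)c1ccc(OC)cc1
F5 | step 3 | 2-iodo-1,3-diisopropoxybenzene | CC(C)Oc1cccc(OC(C)C)c1I
F6 | step 3 | [2,4-dimethoxy-6-(methoxymethoxy)phenyl]boronic acid | COCOc1cc(OC)cc(OC)c1B(O)O
F7 | step 10 | 6-(3-acetyl-2-hydroxy-4,6-dimethoxyphenyl)-5,7-diisopropoxy-2-(4-methoxyphenyl)chromen-4-one | COc1ccc(-c2cc(=O)c3c(OC(C)C)c(-c4c(OC)cc(OC)c(C(C)=O)c4O)c(OC(C)C)cc3o2)cc1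
F8 | step 10 | 1-{3-[5,7-diisopropoxy-2-(4-methoxyphenyl)-4-oxochromen-6-yl]-2-hydroxy-4,6-dimethoxyphenyl}-3-(4-methoxyphenyl)propane-1,3-dione | COc1ccc(-c2cc(=O)c3c(OC(C)C)c(-c4c(OC)cc(OC)c(C(=O)CC(=O)c5ccc(OC)cc5)c4O)c(OC(C)C)cc3o2)cc1
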